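## Retrosynthetic overview

1. Target ⇒ three late operations on the bicyclic core: C7 hydroxyl (enolate oxidation), C3=C4 alkene (Saegusa dehydrogenation) and the ester C–O bond (Yamaguchi) ⇒ bicyclic hydroxy enone + (S)-dienoic acid.
2. Ring A (the ring with the C1 methyl and the C2 oxygen) ⇒ one-carbon ring expansion: semipinacol 1,2-shift of the quaternary ring-fusion carbon of a 1-vinyl hydrindenol. This inserts the CH(CH3) unit next to the quaternary centre and leaves a ketone for the C2 oxygen.
3. Hydrindenone ⇒ proline-catalysed Robinson annulation of 2-methylcyclopentane-1,3-dione with methyl vinyl ketone, which sets the quaternary centre; C1, C2 and C7 are relayed from it.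
4. Side chain ⇒ Doebner condensation of malonic acid with an enal made from (R)-2-methylglycidol (methyl Grignard opening, oxidation, Wittig).
5. Ring order: enone ring B first (annulation), then the five-membered ring is expanded to ring A.

Assumption: (R)-(2-methyloxiran-2-yl)methanol is bought as the single enantiomer.

## Route

Step 1
Reactants: 1 2-methylcyclopentane-1,3-dione; 2 but-3-en-2-one (methyl vinyl ketone)
Product: 5 (S)-7a-methyl-2,3,7,7a-tetrahydro-1H-indene-1,5(6H)-dione (Hajos–Parrish ketone), via triketone 3 (not isolated), via bicyclic ketol 4 (not isolated)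
Conditions: 2 (1.5 equiv), Et3N (cat.), EtOAc, 25 °C; evaporate; (S)-proline (3 mol%), DMF, 20 °C; then H2SO4 (cat.), 95 °C
Reagents that add atoms: none
Why: Michael addition followed by the Hajos–Parrish–Eder–Sauer–Wiechert reaction, in which the (S)-proline enamine aldol differentiates the two enantiotopic ring carbonyls and sets the quaternary centre as S (about 95% ee, raised by crystallisation) before acid dehydration to the enone.

Step 2
Reactants: 5 (S)-7a-methyl-2,3,7,7a-tetrahydro-1H-indene-1,5(6H)-dione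
Product: 6 (1R,7aS)-1-ethenyl-1-hydroxy-7a-methyl-1,2,3,6,7,7a-hexahydro-5H-inden-5-one (hydroxyl cis to the angular methyl)
Conditions: CH2=CHMgBr (1.1 equiv), anhydrous CeCl3 (1.2 equiv), THF, −78 °C; aq. NH4Cl
Reagents that add atoms: vinylmagnesium bromide, C=C[Mg]Br
Why: Organocerium 1,2-addition, expected to prefer the saturated cyclopentanone over the less electrophilic β,β-disubstituted enone and to attack anti to the angular methyl, giving the 1R carbinol (a centre that is destroyed in the next step).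

Step 3
Reactants: 6 (1R,7aS)-1-ethenyl-1-hydroxy-7a-methyl-1,2,3,6,7,7a-hexahydro-5H-inden-5-one
Product: 7 (4aR,5R)-4a,5-dimethyl-4,4a,7,8-tetrahydronaphthalene-2,6(3H,5H)-dione (the two methyls cis)
Conditions: Co(salen) [Co(C16H14N2O2)] (5 mol%), N-fluoro-2,4,6-trimethylpyridinium tetrafluoroborate (1.2 equiv), PhSiH3 (1.2 equiv), PhCF3, 0 to 25 °C
Reagents that add atoms: none
Why: Proposed new method: a trivalent cobalt hydride made from divalent Co(salen), the N-fluoropyridinium oxidant and PhSiH3 transfers a hydrogen atom to the terminal vinyl carbon of 6, the secondary radical is captured and oxidised to a tetravalent alkylcobalt (a cation equivalent), and the electron-rich quaternary C7a, anti to the C–Co bond, shifts to that carbon while the carbinol becomes the ketone (radical-polar crossover semipinacol ring expansion, cyclopentanol to cyclohexanone), the rotamer with the new methyl gauche to the small O–H placing it equatorial and cis to the angular methyl (5R), which should also be the thermodynamic epimer of this enolisable centre; the neutral radical conditions avoid ionising the tertiary allylic alcohol and should leave the electron-poor trisubstituted enone alone, and the closest known reactions are cobalt-salen hydrogen-atom-transfer semipinacol rearrangements of 1-(1-arylvinyl)cyclobutanols and the cationic D-homoannulation of 17-hydroxy steroids in which the quaternary carbon migrates, neither shown for a monosubstituted vinyl group on an unstrained cyclopentanol.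

Step 4
Reactants: 7 (4aR,5R)-4a,5-dimethyl-4,4a,7,8-tetrahydronaphthalene-2,6(3H,5H)-dione
Product: 8 (4aR,5R,6S)-6-hydroxy-4a,5-dimethyl-4,4a,5,6,7,8-hexahydronaphthalen-2(3H)-one (hydroxyl cis to both methyls)
Conditions: LiBH(s-Bu)3 (1.05 equiv), THF, −78 °C; H2O
Reagents that add atoms: none
Why: Bulky-hydride reduction of the saturated ketone from the face opposite the axial angular methyl (equatorial attack, as with 3,3,5-trimethylcyclohexanone) gives the axial 6S alcohol, while the hindered β,β-disubstituted enone is untouched at −78 °C.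

Step 5
Reactants: 9 (R)-(2-methyloxiran-2-yl)methanol
Product: 10 (S)-2-methylbutane-1,2-diol
Conditions: MeMgBr (3 equiv), CuI (10 mol%), THF, −30 to 0 °C; aq. NH4Cl
Reagents that add atoms: methylmagnesium bromide, C[Mg]Br
Why: Copper-catalysed Grignard opening of the 2,2-disubstituted epoxide at its CH2 terminus leaves the stereocentre untouched (the descriptor changes from R to S only because the CIP ranking changes).

Step 6
Reactants: 10 (S)-2-methylbutane-1,2-diol
Product: 12 (S,E)-4-hydroxy-4-methylhex-2-enal, via hydroxy aldehyde 11 (not isolated)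
Conditions: SO3·pyridine, DMSO, i-Pr2NEt, CH2Cl2, 0 °C; then Ph3P=CHCHO (1.3 equiv), 25 to 40 °C
Reagents that add atoms: (triphenylphosphoranylidene)acetaldehyde, O=CC=P(c1ccccc1)(c1ccccc1)c1ccccc1
Why: Parikh–Doering oxidation touches only the primary alcohol (no glycol cleavage, no α-hydrogen to epimerise) and the stabilised formyl ylide then gives the E-enal in a one-flask oxidation–Wittig sequence.

Step 7
Reactants: 12 (S,E)-4-hydroxy-4-methylhex-2-enal; 13 propanedioic acid (malonic acid)
Product: 15 (S,2E,4E)-6-hydroxy-6-methylocta-2,4-dienoic acid, via dienylidenemalonic acid 14 (not isolated)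
Conditions: 13 (2 equiv), pyridine, piperidine (cat.), 80 °C
Reagents that add atoms: none
Why: Knoevenagel–Doebner condensation with decarboxylation (the sorbic acid type) gives the 2E,4E acid directly, and the quaternary C6 excludes deconjugation.

Step 8
Reactants: 8 (4aR,5R,6S)-6-hydroxy-4a,5-dimethyl-4,4a,5,6,7,8-hexahydronaphthalen-2(3H)-one; 15 (S,2E,4E)-6-hydroxy-6-methylocta-2,4-dienoic acid
Product: 17 (1R,2S,8aR)-1,8a-dimethyl-6-oxo-1,2,3,4,6,7,8,8a-octahydronaphthalen-2-yl (S,2E,4E)-6-hydroxy-6-methylocta-2,4-dienoate, via mixed anhydride 16 (not isolated)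
Conditions: 15 (1.3 equiv), 2,4,6-trichlorobenzoyl chloride, Et3N, THF, 25 °C; then 8, DMAP, toluene, 60 °C
Reagents that add atoms: none
Why: Yamaguchi esterification acylates the secondary alcohol with retention, while the tertiary hydroxyl of the acid is too hindered to compete.

Step 9
Reactants: 17 (1R,2S,8aR)-1,8a-dimethyl-6-oxo-1,2,3,4,6,7,8,8a-octahydronaphthalen-2-yl (S,2E,4E)-6-hydroxy-6-methylocta-2,4-dienoate
Product: 20 (1R,2S,8aR)-1,8a-dimethyl-6-oxo-1,2,6,7,8,8a-hexahydronaphthalen-2-yl (S,2E,4E)-6-hydroxy-6-methylocta-2,4-dienoate, via bis-silyl dienol ether 18 (not isolated), via silyl ether dienone 19 (not isolated)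
Conditions: TMSOTf (3 equiv), Et3N (5 equiv), CH2Cl2, 0 °C; then Pd(OAc)2 (1.1 equiv), MeCN, 40 °C; then 1 M HCl, THF, 0 °C
Reagents that add atoms: none
Why: Soft enolisation gives the thermodynamic extended silyl dienol ether (as with steroidal 4-en-3-ones), Saegusa–Ito oxidation then palladates the γ-carbon and β-hydride elimination can only give the linear dienone, and the mild acid work-up frees the tertiary alcohol.

Step 10
Reactants: 20 (1R,2S,8aR)-1,8a-dimethyl-6-oxo-1,2,6,7,8,8a-hexahydronaphthalen-2-yl (S,2E,4E)-6-hydroxy-6-methylocta-2,4-dienoate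
Product: 22 (1R,2S,7R,8aR)-7-hydroxy-1,8a-dimethyl-6-oxo-1,2,6,7,8,8a-hexahydronaphthalen-2-yl (S,2E,4E)-6-hydroxy-6-methylocta-2,4-dienoate (target), via dipotassium dienolate 21 (not isolated)
Conditions: KN(SiMe3)2 (2.3 equiv), THF, −78 °C; then 2-(phenylsulfonyl)-3-phenyloxaziridine (1.3 equiv), −78 °C; AcOH
Reagents that add atoms: 2-(phenylsulfonyl)-3-phenyloxaziridine (Davis oxaziridine), O=S(=O)(c1ccccc1)N1OC1c1ccccc1
Why: Kinetic α′-deprotonation and Davis enolate hydroxylation from the face opposite the pseudoaxial angular methyl give the 7R alcohol, trans to that methyl, which is also the equatorial, thermodynamically preferred ketol.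

## Compound list

1 | 2-methylcyclopentane-1,3-dione | CC1C(=O)CCC1=O | starting material
2 | but-3-en-2-one (methyl vinyl ketone) | CC(=O)C=C | starting material
3 | 2-methyl-2-(3-oxobutyl)cyclopentane-1,3-dione | CC(=O)CCC1(C)C(=O)CCC1=O | intermediate
4 | (3aS,7aS)-3a-hydroxy-7a-methylhexahydro-1H-indene-1,5(4H)-dione | C[C@]12CCC(=O)C[C@@]1(O)CCC2=O | intermediate
5 | (S)-7a-methyl-2,3,7,7a-tetrahydro-1H-indene-1,5(6H)-dione | C[C@]12CCC(=O)C=C1CCC2=O | intermediate
6 | (1R,7aS)-1-ethenyl-1-hydroxy-7a-methyl-1,2,3,6,7,7a-hexahydro-5H-inden-5-one | C[C@]12CCC(=O)C=C1CC[C@@]2(O)C=C | intermediate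
7 | (4aR,5R)-4a,5-dimethyl-4,4a,7,8-tetrahydronaphthalene-2,6(3H,5H)-dione | O=C1CCC2=CC(=O)CC[C@]2(C)[C@H]1C | intermediate
8 | (4aR,5R,6S)-6-hydroxy-4a,5-dimethyl-4,4a,5,6,7,8-hexahydronaphthalen-2(3H)-one | O[C@H]1CCC2=CC(=O)CC[C@]2(C)[C@H]1C | intermediate
9 | (R)-(2-methyloxiran-2-yl)methanol | C[C@@]1(CO)CO1 | starting material
10 | (S)-2-methylbutane-1,2-diol | CC[C@](C)(O)CO | intermediate
11 | (S)-2-hydroxy-2-methylbutanal | CC[C@](C)(O)C=O | intermediate
12 | (S,E)-4-hydroxy-4-methylhex-2-enal | CC[C@](C)(O)/C=C/C=O | intermediate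
13 | propanedioic acid (malonic acid) | OC(=O)CC(=O)O | starting material
14 | 2-[(S,E)-4-hydroxy-4-methylhex-2-en-1-ylidene]propanedioic acid | CC[C@](C)(O)/C=C/C=C(C(=O)O)C(=O)O | intermediate
15 | (S,2E,4E)-6-hydroxy-6-methylocta-2,4-dienoic acid | CC[C@](C)(O)/C=C/C=C/C(=O)O | intermediate
16 | (S,2E,4E)-6-hydroxy-6-methylocta-2,4-dienoic 2,4,6-trichlorobenzoic anhydride | CC[C@](C)(O)/C=C/C=C/C(=O)OC(=O)c1c(Cl)cc(Cl)cc1Cl | intermediate
17 | (1R,2S,8aR)-1,8a-dimethyl-6-oxo-1,2,3,4,6,7,8,8a-octahydronaphthalen-2-yl (S,2E,4E)-6-hydroxy-6-methylocta-2,4-dienoate | CC[C@](C)(O)/C=C/C=C/C(=O)O[C@H]1CCC2=CC(=O)CC[C@]2(C)[C@H]1C | intermediate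
18 | (1R,2S,8aR)-1,8a-dimethyl-6-(trimethylsilyloxy)-1,2,3,7,8,8a-hexahydronaphthalen-2-yl (S,2E,4E)-6-methyl-6-(trimethylsilyloxy)octa-2,4-dienoate | CC[C@](C)(O[Si](C)(C)C)/C=C/C=C/C(=O)O[C@H]1CC=C2C=C(O[Si](C)(C)C)CC[C@]2(C)[C@H]1C | intermediate
19 | (1R,2S,8aR)-1,8a-dimethyl-6-oxo-1,2,6,7,8,8a-hexahydronaphthalen-2-yl (S,2E,4E)-6-methyl-6-(trimethylsilyloxy)octa-2,4-dienoate | CC[C@](C)(O[Si](C)(C)C)/C=C/C=C/C(=O)O[C@H]1C=CC2=CC(=O)CC[C@]2(C)[C@H]1C | intermediate
20 | (1R,2S,8aR)-1,8a-dimethyl-6-oxo-1,2,6,7,8,8a-hexahydronaphthalen-2-yl (S,2E,4E)-6-hydroxy-6-methylocta-2,4-dienoate | CC[C@](C)(O)/C=C/C=C/C(=O)O[C@H]1C=CC2=CC(=O)CC[C@]2(C)[C@H]1C | intermediate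
21 | dipotassium salt of 20 (C7 enolate of the dienone and tertiary alkoxide) | CC[C@](C)(O[K])/C=C/C=C/C(=O)O[C@H]1C=CC2=CC(O[K])=CC[C@]2(C)[C@H]1C | intermediate
22 | (1R,2S,7R,8aR)-7-hydroxy-1,8a-dimethyl-6-oxo-1,2,6,7,8,8a-hexahydronaphthalen-2-yl (S,2E,4E)-6-hydroxy-6-methylocta-2,4-dienoate | CC[C@](C)(O)/C=C/C=C/C(=O)O[C@H]1C=CC2=CC(=O)[C@H](O)C[C@]2(C)[C@H]1C | target

## Step count and risks

Total step count: 10. Longest linear sequence: 7 (steps 1, 2, 3, 4, 8, 9, 10); the side chain (steps 5 to 7) joins at step 8.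

The three steps most likely to fail:

**Step 3 (the new ring expansion).** The alkylcobalt intermediate could close to an epoxide, the ring CH2 could migrate instead of the quaternary carbon, or the enone could be reduced. The fallback uses known chemistry, sets out from 6 and comes back at 7. Hydroxyl-directed epoxidation of 6 (VO(acac)2, t-BuOOH, CH2Cl2) gives the epoxy alcohol F1. An epoxy-alcohol semipinacol rearrangement (BF3·OEt2, CH2Cl2, −78 °C; the quaternary carbon migrates to the opening oxirane carbon) gives the ring-expanded hydroxymethyl diketone F2. Mesylation and elimination (MsCl, Et3N, then DBU) give the methylidene enedione F3, in which the epimeric centre is erased. Chemoselective conjugate reduction of the unhindered exocyclic enone ([(Ph3P)CuH]6, benzene, 25 °C, then aq. NH4Cl) with protonation to the equatorial methyl returns 7.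

**Step 2 (chemoselective vinylation).** The hindered cyclopentanone may not outrun 1,2-addition to the enone. The fallback sets out from 5 and comes back at 6. Selective thioketalisation of the conjugated carbonyl (HSCH2CH2SH, BF3·OEt2, MeOH, 25 °C, as known for Wieland–Miescher-type enediones) gives the enone dithioketal F4. Vinyl addition (CH2=CHMgBr, CeCl3, THF, −78 °C) gives the vinyl carbinol dithioketal F5. Dethioketalisation (MeI, CaCO3, aqueous MeCN) returns 6.

**Step 8 (esterification).** The alcohol of 8 is axial, 1,3-diaxial to the angular methyl and next to the secondary methyl, so acylation with the bulky mixed anhydride may be slow. The fallback sets out from 8, uses enal 12 directly (steps 7 is then not needed) and comes back at 17. Acylation with the small, very reactive bromoacetyl bromide (pyridine, CH2Cl2, 0 °C) gives the bromoacetate F6. An Arbuzov reaction (P(OEt)3, 110 °C) gives the phosphonoacetate F7. A Masamune–Roush Horner–Wadsworth–Emmons reaction with 12 (LiCl, DBU, MeCN, 25 °C) builds the 2E,4E-dienoate on the core and returns 17.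

## Further compounds

F1 | step 3 | (1S,7aS)-1-hydroxy-7a-methyl-1-(oxiran-2-yl)-1,2,3,6,7,7a-hexahydro-5H-inden-5-one (both epimers at the oxirane carbon) | C[C@]12CCC(=O)C=C1CC[C@@]2(O)C1CO1
F2 | step 3 | (4aR)-5-(hydroxymethyl)-4a-methyl-4,4a,7,8-tetrahydronaphthalene-2,6(3H,5H)-dione (both epimers at C5) | O=C1CCC2=CC(=O)CC[C@]2(C)C1CO
F3 | step 3 | (S)-4a-methyl-5-methylidene-4,4a,7,8-tetrahydronaphthalene-2,6(3H,5H)-dione | O=C1CCC2=CC(=O)CC[C@]2(C)C1=C
F4 | step 2 | (7a'S)-7a'-methyl-2',3',7',7a'-tetrahydrospiro[1,3-dithiolane-2,5'-inden]-1'(6'H)-one | C[C@]12CCC3(SCCS3)C=C1CCC2=O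
F5 | step 2 | (1'R,7a'S)-1'-ethenyl-7a'-methyl-1',2',3',6',7',7a'-hexahydrospiro[1,3-dithiolane-2,5'-inden]-1'-ol | C[C@]12CCC3(SCCS3)C=C1CC[C@@]2(O)C=C
F6 | step 8 | (1R,2S,8aR)-1,8a-dimethyl-6-oxo-1,2,3,4,6,7,8,8a-octahydronaphthalen-2-yl 2-bromoacetate | BrCC(=O)O[C@H]1CCC2=CC(=O)CC[C@]2(C)[C@H]1C
F7 | step 8 | (1R,2S,8aR)-1,8a-dimethyl-6-oxo-1,2,3,4,6,7,8,8a-octahydronaphthalen-2-yl 2-(diethoxyphosphoryl)acetate | CCOP(=O)(OCC)CC(=O)O[C@H]1CCC2=CC(=O)CC[C@]2(C)[C@H]1C
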